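**Overview**
Atom labels: ring C1 (CH2OAc), C2 (CHO), C3 (stereocentre), C4, C5; C1′ is the exocyclic CH(CHO). The formyl-bearing ring carbon C2 is bonded directly to C3, and C3 lies β to the formyl group on C1′, so the cyclopentene C1–C5 is the Rauhut–Currier isomer of an achiral open-chain bis-enal.
Retrosynthetic cuts, in order: the ring bond C2–C3; the C=C of the α-branched enal (aldol condensation) into a C13 aldehyde and an acetoxymethyl aldehyde; then the geranyl CH2–CH2 bond of the first and the alkyl–alkene bond next to CH2OAc of the second, both leading back to one three-carbon acetal Grignard reagent.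
Forward: the Grignard reagent is made once and used twice (coupling with geranyl bromide; carbomagnesiation of a monosilylated butynediol); acetylation, hydrolysis, aldol condensation, desilylation and oxidation complete the C20 chain, and the only ring is closed last.
Stereochemistry: C3 (R) comes from the chiral secondary amine of the ring closure; C1′ (S) is relayed from C3 by convex-face protonation of a cis-fused bicyclic intermediate; the (E)-trisubstituted chain alkene comes unchanged from geranyl bromide.

Key step: step 12

Assumption: the (S)-amine, C[Si](C)(C)OC(c1ccccc1)(c1ccccc1)[C@@H]1CCCN1, is assigned from the usual face-shielding model of diarylprolinol silyl ether enamines combined with a cis-fused oxa-[4+2] topology; the geometry of the acetoxymethyl enal is irrelevant because the dienamine erases it.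

**Route**

Step 1
Reactants: 1 2-(2-bromoethyl)-1,3-dioxolane
Product: 2 [2-(1,3-dioxolan-2-yl)ethyl]magnesium bromide (titrated THF solution)
Conditions: Mg turnings (1.3 equiv), I2 (one crystal), THF, 20–28 °C; decanted, titrated, kept at 0 °C
Reagents that add atoms: magnesium, [Mg]
Why: Grignard reagent formation by insertion of magnesium into the primary C–Br bond is kept below 30 °C because this β-acetal organomagnesium decays on warming; one batch, made when 3 and 8 are both in hand, is divided between steps 2 and 6.

Step 2
Reactants: 2 [2-(1,3-dioxolan-2-yl)ethyl]magnesium bromide; 3 geranyl bromide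
Product: 4 2-[(4E)-5,9-dimethyldeca-4,8-dien-1-yl]-1,3-dioxolane
Conditions: 3, Li2CuCl4 (3 mol%), THF, −10 °C; 2 (1.2 equiv) added slowly, −10 → 0 °C; aq NH4Cl
Reagents that add atoms: none
Why: Li2CuCl4-catalysed cross-coupling of a primary alkyl Grignard reagent with a primary allylic bromide proceeds by SN2 substitution at low temperature in THF, so the (E)-alkene of the geranyl unit should be carried over unchanged.

Step 3
Reactants: 4 2-[(4E)-5,9-dimethyldeca-4,8-dien-1-yl]-1,3-dioxolane
Product: 5 (5E)-6,10-dimethylundeca-5,9-dienal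
Conditions: AcOH/THF/H2O (3:1:1), 60 °C
Reagents that add atoms: water, O
Why: Acid-catalysed hydrolysis of a 1,3-dioxolane, in which warm aqueous acetic acid is too weak to hydrate or cyclise the trisubstituted alkenes.

Step 4
Reactants: 5 (5E)-6,10-dimethylundeca-5,9-dienal
Product: 6 (1E,5E)-N-tert-butyl-6,10-dimethylundeca-5,9-dien-1-imine
Conditions: t-BuNH2, 4 Å molecular sieves, Et2O, 0 °C → rt; filtered, concentrated, used crude
Reagents that add atoms: tert-butylamine, CC(C)(C)N
Why: Imine formation from an unhindered aldehyde and a primary amine is driven by removal of water, and the bulky tert-butyl group suppresses self-condensation of the aldimine.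

Step 5
Reactants: 7 but-2-yne-1,4-diol
Product: 8 4-[(tert-butyldiphenylsilyl)oxy]but-2-yn-1-ol
Conditions: TBDPSCl (1 equiv), 7 (3 equiv), imidazole, THF/DMF, 0 °C → rt
Reagents that add atoms: tert-butyl(chloro)diphenylsilane (TBDPSCl), CC(C)(C)[Si](Cl)(c1ccccc1)c1ccccc1
Why: Statistical monosilylation of a symmetrical diol used in excess gives the mono-ether, and the TBDPS group is chosen because it should survive the organometallic step and both acidic treatments that follow.

Step 6
Reactants: 8 4-[(tert-butyldiphenylsilyl)oxy]but-2-yn-1-ol; 2 [2-(1,3-dioxolan-2-yl)ethyl]magnesium bromide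
Product: 10 (2E)-4-[(tert-butyldiphenylsilyl)oxy]-2-[2-(1,3-dioxolan-2-yl)ethyl]but-2-en-1-ol, via magnesium chelate 9 (not isolated)
Conditions: 8, CuI (15 mol%), THF, −20 °C; 2 (3.5 equiv, THF solution from step 1), −20 → 20 °C; aq NH4Cl
Reagents that add atoms: none
Why: In this hydroxyl-directed copper-catalysed anti-carbomagnesiation of a propargylic alcohol the magnesium alkoxide steers the alkyl group to the proximal alkyne carbon and magnesium to the distal one, closing the five-membered chelate 9, whose protonation with retention fixes the E geometry (CH2OH and CH2OSi trans).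

Step 7
Reactants: 10 (2E)-4-[(tert-butyldiphenylsilyl)oxy]-2-[2-(1,3-dioxolan-2-yl)ethyl]but-2-en-1-ol
Product: 11 (2E)-4-[(tert-butyldiphenylsilyl)oxy]-2-[2-(1,3-dioxolan-2-yl)ethyl]but-2-en-1-yl acetate
Conditions: Ac2O, Et3N, 4-(dimethylamino)pyridine (5 mol%), CH2Cl2, 0 °C
Reagents that add atoms: acetic anhydride, CC(=O)OC(C)=O
Why: Nucleophile-catalysed acylation of the primary allylic alcohol is routine, and acetylating before the acetal is opened prevents lactol formation between the hydroxyl group and the aldehyde.

Step 8
Reactants: 11 (2E)-4-[(tert-butyldiphenylsilyl)oxy]-2-[2-(1,3-dioxolan-2-yl)ethyl]but-2-en-1-yl acetate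
Product: 12 (2E)-4-[(tert-butyldiphenylsilyl)oxy]-2-(3-oxopropyl)but-2-en-1-yl acetate
Conditions: AcOH/THF/H2O (3:1:1), 50 °C
Reagents that add atoms: water, O
Why: Acid-catalysed dioxolane hydrolysis as in step 3, under which the allylic acetate is stable in the acetic acid medium and the TBDPS ether is inert to weak acid.

Step 9
Reactants: 6 (1E,5E)-N-tert-butyl-6,10-dimethylundeca-5,9-dien-1-imine; 12 (2E)-4-[(tert-butyldiphenylsilyl)oxy]-2-(3-oxopropyl)but-2-en-1-yl acetate
Product: 15 (2E,5E,9E)-2-{2-[(tert-butyldiphenylsilyl)oxy]ethylidene}-6-formyl-10,14-dimethylpentadeca-5,9,13-trien-1-yl acetate, via lithiated imine 13 (not isolated), via hydroxy imine 14 (not isolated)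
Conditions: 6, LiN(iPr)2, THF, −78 → 0 °C; 12, −78 °C; then aq oxalic acid, THF, rt
Reagents that add atoms: water, O
Why: In this directed aldol condensation through a metallated imine (aza-enolate) the lithiated aldimine should add to the aldehyde of 12 at −78 °C much faster than to the acetate, and mild acid then dehydrates the β-hydroxy imine and hydrolyses the C=N bond to the thermodynamically preferred (E)-2-alkyl enal, removing the two transient stereocentres of 14.

Step 10
Reactants: 15 (2E,5E,9E)-2-{2-[(tert-butyldiphenylsilyl)oxy]ethylidene}-6-formyl-10,14-dimethylpentadeca-5,9,13-trien-1-yl acetate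
Product: 16 (2E,5E,9E)-6-formyl-2-(2-hydroxyethylidene)-10,14-dimethylpentadeca-5,9,13-trien-1-yl acetate
Conditions: Bu4NF, AcOH (1:1), THF, 0 °C → rt
Reagents that add atoms: none
Why: Fluoride-mediated cleavage of the silyl ether, buffered with acetic acid, keeps the enal and the acetate away from base, and acetyl migration is ruled out because the two CH2O groups are trans across the alkene.

Step 11
Reactants: 16 (2E,5E,9E)-6-formyl-2-(2-hydroxyethylidene)-10,14-dimethylpentadeca-5,9,13-trien-1-yl acetate
Product: 17 (2E,5E,9E)-6-formyl-10,14-dimethyl-2-(2-oxoethylidene)pentadeca-5,9,13-trien-1-yl acetate (the acyclic bis-enal, an achiral isomer of the target)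
Conditions: MnO2 (activated, excess), CH2Cl2, rt
Reagents that add atoms: none
Why: Chemoselective MnO2 oxidation of a primary allylic alcohol to the enal leaves the existing aldehyde, the acetate and the isolated alkenes untouched, and any E/Z scrambling of the new enal is harmless because the next step erases that geometry.

Step 12
Reactants: 17 (2E,5E,9E)-6-formyl-10,14-dimethyl-2-(2-oxoethylidene)pentadeca-5,9,13-trien-1-yl acetate
Product: 18 {(3R)-2-formyl-3-[(2S,5E)-6,10-dimethyl-1-oxoundeca-5,9-dien-2-yl]cyclopent-1-en-1-yl}methyl acetate (CNP0280859.1)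
Conditions: (S)-2-[diphenyl(trimethylsilyloxy)methyl]pyrrolidine (20 mol%), PhCO2H (20 mol%), CH2Cl2, 0 °C → rt
Reagents that add atoms: none
Why: The unhindered β,β-disubstituted enal of 17 condenses with the amine and loses a γ-proton to a dienamine, whereas the α-branched enal condenses poorly and serves only as acceptor; the dienamine α-carbon bonds to the acceptor β-carbon in a transition state that amounts to an intramolecular hetero-Diels–Alder reaction (enamine C=C as 2π partner, acceptor enal as oxadiene), giving a cis-fused cyclopenta[c]pyran aminal that is protonated at its enol-ether carbon, ring-opens to a β,γ-unsaturated iminium ion, returns to conjugation (C1=C2) and is hydrolysed to 18 and the amine. The closest known reaction type is the dienamine-mediated intramolecular Rauhut–Currier cyclisation of bis-enals joined by a three-atom tether, which gives 2-formylcyclopentenes under secondary-amine catalysis, together with the kindred enamine/enal closures used for iridoid skeletons. The cyclopentene is closed 5-exo-trig through the C2–C3 bond, and because the change is a pure isomerisation the acetate, both aldehydes and the chain alkenes need no further adjustment. C3 (R) is set by the amine: its diphenyl(trimethylsilyloxy)methyl group blocks one face of the (E)-enamine, the acceptor is engaged on the open face, and the cis ring fusion translates this into the R configuration. The exocyclic centre (S) is set by relay from C3, the proton being delivered to the enol carbon on the convex face of the cis-fused bicycle, syn to H-3. The step needs α- rather than γ-attack, one acceptor face and convex-face protonation, secured respectively by the six-membered oxa-[4+2] array that only the α-carbon can complete while closing a five-membered ring, by the shielding group of the amine, and by the cis fusion.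

**Compound list**
1 | 2-(2-bromoethyl)-1,3-dioxolane | BrCCC1OCCO1 | starting material
2 | [2-(1,3-dioxolan-2-yl)ethyl]magnesium bromide | Br[Mg]CCC1OCCO1 | intermediate
3 | geranyl bromide, (2E)-1-bromo-3,7-dimethylocta-2,6-diene | CC(C)=CCC/C(C)=C/CBr | starting material
4 | 2-[(4E)-5,9-dimethyldeca-4,8-dien-1-yl]-1,3-dioxolane | CC(C)=CCC/C(C)=C/CCCC1OCCO1 | intermediate
5 | (5E)-6,10-dimethylundeca-5,9-dienal | CC(C)=CCC/C(C)=C/CCCC=O | intermediate
6 | (1E,5E)-N-tert-butyl-6,10-dimethylundeca-5,9-dien-1-imine | CC(C)=CCC/C(C)=C/CCC/C=N/C(C)(C)C | intermediate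
7 | but-2-yne-1,4-diol | OCC#CCO | starting material
8 | 4-[(tert-butyldiphenylsilyl)oxy]but-2-yn-1-ol | OCC#CCO[Si](C(C)(C)C)(c1ccccc1)c1ccccc1 | intermediate
9 | 3-{[(tert-butyldiphenylsilyl)oxy]methyl}-4-[2-(1,3-dioxolan-2-yl)ethyl]-2,5-dihydro-1,2-oxamagnesole (cyclic alkenylmagnesium alkoxide) | CC(C)(C)[Si](OCC1=C(CCC2OCCO2)CO[Mg]1)(c1ccccc1)c1ccccc1 | intermediate
10 | (2E)-4-[(tert-butyldiphenylsilyl)oxy]-2-[2-(1,3-dioxolan-2-yl)ethyl]but-2-en-1-ol | OC/C(CCC1OCCO1)=C/CO[Si](C(C)(C)C)(c1ccccc1)c1ccccc1 | intermediate
11 | (2E)-4-[(tert-butyldiphenylsilyl)oxy]-2-[2-(1,3-dioxolan-2-yl)ethyl]but-2-en-1-yl acetate | CC(=O)OC/C(CCC1OCCO1)=C/CO[Si](C(C)(C)C)(c1ccccc1)c1ccccc1 | intermediate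
12 | (2E)-4-[(tert-butyldiphenylsilyl)oxy]-2-(3-oxopropyl)but-2-en-1-yl acetate | CC(=O)OC/C(CCC=O)=C/CO[Si](C(C)(C)C)(c1ccccc1)c1ccccc1 | intermediate
13 | lithium tert-butyl[(5E)-6,10-dimethylundeca-1,5,9-trien-1-yl]amide (lithiated imine of 6) | CC(C)=CCC/C(C)=C/CCC=CN([Li])C(C)(C)C | intermediate
14 | (2E,9E)-6-[(E)-(tert-butylimino)methyl]-2-{2-[(tert-butyldiphenylsilyl)oxy]ethylidene}-5-hydroxy-10,14-dimethylpentadeca-9,13-dien-1-yl acetate, mixture of diastereomers at C5 and C6 | CC(=O)OC/C(CCC(O)C(CC/C=C(\C)CCC=C(C)C)/C=N/C(C)(C)C)=C/CO[Si](C(C)(C)C)(c1ccccc1)c1ccccc1 | intermediate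
15 | (2E,5E,9E)-2-{2-[(tert-butyldiphenylsilyl)oxy]ethylidene}-6-formyl-10,14-dimethylpentadeca-5,9,13-trien-1-yl acetate | CC(=O)OC/C(CC/C=C(/C=O)CC/C=C(\C)CCC=C(C)C)=C/CO[Si](C(C)(C)C)(c1ccccc1)c1ccccc1 | intermediate
16 | (2E,5E,9E)-6-formyl-2-(2-hydroxyethylidene)-10,14-dimethylpentadeca-5,9,13-trien-1-yl acetate | CC(=O)OC/C(CC/C=C(/C=O)CC/C=C(\C)CCC=C(C)C)=C/CO | intermediate
17 | (2E,5E,9E)-6-formyl-10,14-dimethyl-2-(2-oxoethylidene)pentadeca-5,9,13-trien-1-yl acetate | CC(=O)OC/C(CC/C=C(/C=O)CC/C=C(\C)CCC=C(C)C)=C/C=O | intermediate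
18 | {(3R)-2-formyl-3-[(2S,5E)-6,10-dimethyl-1-oxoundeca-5,9-dien-2-yl]cyclopent-1-en-1-yl}methyl acetate | CC(=O)OCC1=C(C=O)[C@@H]([C@@H](C=O)CC/C=C(\C)CCC=C(C)C)CC1 | target

**Totals**
Total step count: 12.
Longest linear sequence: 8 steps (steps 5 to 12 from but-2-yne-1,4-diol; the branches from the bromoacetal through steps 1, 2, 3, 4, 9–12 or through steps 1, 6–12 are equally long).

**Steps most likely to fail**

Step 12. What may go wrong: proton transfer to the enol carbon of the bicyclic aminal on both faces, together with amine-mediated epimerisation of the α-formyl centre, so that the exocyclic centre is formed without control while C3 is set correctly. The fallback sets out from 17 and comes back at 18, and it changes the way the exocyclic centre is secured, from kinetic proton delivery to separation with thermodynamic recycling. The ring closure is then asked only to fix C3. The cyclisation mixture is separated by chromatography into 18 and its exocyclic epimer, {(3R)-2-formyl-3-[(2R,5E)-6,10-dimethyl-1-oxoundeca-5,9-dien-2-yl]cyclopent-1-en-1-yl}methyl acetate F8. In a separate operation F8 is re-equilibrated at the α-formyl centre alone through its enamine (catalytic pyrrolidine/PhCO2H, CH2Cl2, rt); C3 has no acidifying neighbour and should not epimerise. The equilibrium mixture is separated again, so that repeated cycles should funnel the material into 18.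

Step 6. What may go wrong: thermal decay of Grignard reagent 2 during the slow carbometallation, delivery of the alkyl group to the wrong alkyne carbon, or β-elimination of the silyloxy group to an allene. The fallback replaces carbometallation by hydrometallation and cross-coupling; it sets out from 7 and comes back at 10. Monoalkylation of excess 7 (NaH, 4-methoxybenzyl chloride, THF/DMF) should give 4-[(4-methoxybenzyl)oxy]but-2-yn-1-ol F1. Hydroxyl-directed trans-hydroalumination with NaAlH2(OCH2CH2OMe)2 followed by I2 at −78 °C should give (2Z)-3-iodo-4-[(4-methoxybenzyl)oxy]but-2-en-1-ol F2, in which iodine marks the carbon that must carry the side chain. Silylation (TBDPSCl, imidazole) gives tert-butyl({(2Z)-3-iodo-4-[(4-methoxybenzyl)oxy]but-2-en-1-yl}oxy)diphenylsilane F3. Hydroboration of commercial 2-vinyl-1,3-dioxolane (C=CC1OCCO1) with 9-borabicyclo[3.3.1]nonane gives 9-[2-(1,3-dioxolan-2-yl)ethyl]-9-borabicyclo[3.3.1]nonane F4. F4 is coupled with F3 in a B-alkyl Suzuki–Miyaura reaction (PdCl2(dppf), aq K3PO4, THF/DMF, rt; zerovalent palladium inserts into the C–I bond with retention) to tert-butyl({(2E)-3-[2-(1,3-dioxolan-2-yl)ethyl]-4-[(4-methoxybenzyl)oxy]but-2-en-1-yl}oxy)diphenylsilane F5. Oxidative removal of the 4-methoxybenzyl group (2,3-dichloro-5,6-dicyano-1,4-benzoquinone, CH2Cl2/pH 7 buffer) then frees the hydroxymethyl group on the substituted carbon and should deliver 10 with the same E geometry.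

Step 9. What may go wrong: retro-aldol cleavage and incomplete dehydration of the β-hydroxy imine during the acidic work-up, and proton transfer from the enolisable aldehyde to the basic aza-enolate. The fallback forms the C=C bond by Peterson olefination instead of aldol addition and dehydration; it sets out from 6 and comes back at 15. Compound 6 is metallated as in step 9 and C-silylated with Et3SiCl to (1E,5E)-N-tert-butyl-6,10-dimethyl-2-(triethylsilyl)undeca-5,9-dien-1-imine F6. A second metallation (LiN(iPr)2, THF, −78 °C) gives a silyl-stabilised, less basic aza-enolate. Its addition to 12 should be followed by spontaneous loss of lithium triethylsilanolate, giving directly the unsaturated imine, (2E,5E,9E)-6-[(E)-(tert-butylimino)methyl]-2-{2-[(tert-butyldiphenylsilyl)oxy]ethylidene}-10,14-dimethylpentadeca-5,9,13-trien-1-yl acetate F7. Brief treatment with aqueous oxalic acid hydrolyses F7 to 15 with equilibration to the E enal.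

**Further compounds**
F1 | step 6 | 4-[(4-methoxybenzyl)oxy]but-2-yn-1-ol | OCC#CCOCc1ccc(OC)cc1
F2 | step 6 | (2Z)-3-iodo-4-[(4-methoxybenzyl)oxy]but-2-en-1-ol | OC/C=C(\I)COCc1ccc(OC)cc1
F3 | step 6 | tert-butyl({(2Z)-3-iodo-4-[(4-methoxybenzyl)oxy]but-2-en-1-yl}oxy)diphenylsilane | CC(C)(C)[Si](OC/C=C(\I)COCc1ccc(OC)cc1)(c1ccccc1)c1ccccc1
F4 | step 6 | 9-[2-(1,3-dioxolan-2-yl)ethyl]-9-borabicyclo[3.3.1]nonane | C1CC2CCCC(C1)B2CCC1OCCO1
F5 | step 6 | tert-butyl({(2E)-3-[2-(1,3-dioxolan-2-yl)ethyl]-4-[(4-methoxybenzyl)oxy]but-2-en-1-yl}oxy)diphenylsilane | CC(C)(C)[Si](OC/C=C(\CCC1OCCO1)COCc1ccc(OC)cc1)(c1ccccc1)c1ccccc1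
F6 | step 9 | (1E,5E)-N-tert-butyl-6,10-dimethyl-2-(triethylsilyl)undeca-5,9-dien-1-imine | CC(C)=CCC/C(C)=C/CCC(/C=N/C(C)(C)C)[Si](CC)(CC)CC
F7 | step 9 | (2E,5E,9E)-6-[(E)-(tert-butylimino)methyl]-2-{2-[(tert-butyldiphenylsilyl)oxy]ethylidene}-10,14-dimethylpentadeca-5,9,13-trien-1-yl acetate | CC(=O)OC/C(CC/C=C(/C=N/C(C)(C)C)CC/C=C(\C)CCC=C(C)C)=C/CO[Si](C(C)(C)C)(c1ccccc1)c1ccccc1
F8 | step 12 | {(3R)-2-formyl-3-[(2R,5E)-6,10-dimethyl-1-oxoundeca-5,9-dien-2-yl]cyclopent-1-en-1-yl}methyl acetate | CC(=O)OCC1=C(C=O)[C@@H]([C@H](C=O)CC/C=C(\C)CCC=C(C)C)CC1
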